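**Retrosynthetic overview**

- The butenolide is numbered O1, C2 (carbonyl), C3, C4, C5, with exocyclic C6 and side-chain carbinol C1'. The route rests on two features: C4–Br lies β and the C1' carbinol α to the C2 carbonyl (a β-bromo Baylis–Hillman pattern), and C5=C6Br2 is a C5(H)–C6Br3 unit less HBr.
- C5=C6 comes from E1cB loss of HBr from a 5-(tribromomethyl)butenolide. O1–C2 comes from lactonisation of the C5 hydroxyl onto a cis ester; this is the only ring and it closes after the key step.
- C4–Br and C3–C1' are formed together in an enantioselective three-component bromo-aldol of bromotrimethylsilane, a C5-silyloxy C6-tribromo ynoate and butanal, which sets (R)-C1' and the alkene geometry.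
- The ynoate comes from the C4–C5 bond between lithiated methyl propiolate and bromal, then O-silylation; C5 is made racemic because it is erased at the end.

Key step: step 3

Assumption: one enantiomer of the diphenylprolinol-derived oxazaborolidinium, chosen by trial, is taken to leave the Si face of bound butanal open, which gives (R)-C1'; the sense of induction should be checked on the first sample.

**Step 1**
Reactants: 1 methyl propiolate; 2 bromal (anhydrous tribromoacetaldehyde)
Product: 5 methyl 5,5,5-tribromo-4-hydroxypent-2-ynoate (racemic), via lithium methyl propiolate 3 (not isolated), via lithium alkoxide 4 (not isolated)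
Conditions: LiN(SiMe3)2 (1.05 equiv), THF, −78 °C; then 2, −78 °C; AcOH quench at −78 °C
Reagents that add atoms: none
Why: 1,2-addition of a lithium acetylide to a non-enolisable, very electrophilic aldehyde, run and quenched at −78 °C so that lithium methyl propiolate survives and the tribromomethyl alkoxide does not undergo haloform-type cleavage; the new C5 centre is left racemic because step 5 destroys it.

**Step 2**
Reactants: 5 methyl 5,5,5-tribromo-4-hydroxypent-2-ynoate
Product: 6 methyl 5,5,5-tribromo-4-[(tert-butyldimethylsilyl)oxy]pent-2-ynoate (racemic)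
Conditions: TBSOTf, 2,6-lutidine, CH2Cl2, −78 → 0 °C
Reagents that add atoms: tert-butyldimethylsilyl trifluoromethanesulfonate, CC(C)(C)[Si](C)(C)OS(=O)(=O)C(F)(F)F
Why: O-silylation with a silyl triflate and a hindered pyridine base, the standard method for hindered, weakly nucleophilic secondary alcohols, caps the acidic carbinol so that it cannot consume bromotrimethylsilane or release HBr in step 3.

**Step 3**
Reactants: 6 methyl 5,5,5-tribromo-4-[(tert-butyldimethylsilyl)oxy]pent-2-ynoate; 7 butanal; 8 bromotrimethylsilane
Product: 11 methyl (2E)-3,5,5,5-tetrabromo-4-[(tert-butyldimethylsilyl)oxy]-2-[(1R)-1-hydroxybutyl]pent-2-enoate (both epimers at ring C5), via silyl bromoallenolate 9 (not isolated), via O-trimethylsilyl ether 10 (not isolated)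
Conditions: 3,3-diphenyl-1-(2-methylphenyl)tetrahydro-1H,3H-pyrrolo[1,2-c][1,3,2]oxazaborole (20 mol%, enantiomer as required for (R)-C1'), Tf2NH (20 mol%), 7 (1.5 equiv), 8 (1.3 equiv, added last), EtCN, −78 → −40 °C; then 1 M HCl, THF, 0 °C
Reagents that add atoms: none
Why: Proposed new method: the N-protonated oxazaborolidine, a strong chiral Lewis acid in equilibrium with Me3SiNTf2, activates ynoate 6 so that bromide from 8 adds in conjugate fashion at C4 to give silyl bromoallenolate 9, whose C3 then attacks boron-bound butanal in a Mukaiyama-type aldol addition, silyl transfer giving 10 and freeing the catalyst, and dilute acid cleaving the O–SiMe3 bond to give 11. The closest known reaction type is the catalytic enantioselective three-component iodo-aldol of iodotrimethylsilane, propiolate esters and aldehydes under this catalyst class, together with stoichiometric Lewis-acid bromo- and iodo-aldols of ynoates and ynones; bromide as the halide and a C4-branched internal ynoate go beyond it, but the inductively withdrawing silyloxy(tribromomethyl)methyl group raises the electrophilicity of C4 and should offset the lower reactivity of bromide. No ring is closed in this step. (R)-C1' is set by the catalyst, which holds butanal through B–O coordination and a formyl C–H···O contact and leaves only the Si face open to C3. The step also needs the alkene geometry: the nucleophilic lobe at C3 lies in the plane of the two C4 substituents, and approach of the aldehyde past the small bromine instead of the bulky CH(OTBS)CBr3 group places C1' cis to Br and the ester cis to C5, as lactonisation requires. The racemic C5 centre only doubles the product into two epimers that converge in step 5.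

**Step 4**
Reactants: 11 methyl (2E)-3,5,5,5-tetrabromo-4-[(tert-butyldimethylsilyl)oxy]-2-[(1R)-1-hydroxybutyl]pent-2-enoate
Product: 13 4-bromo-3-[(1R)-1-hydroxybutyl]-5-(tribromomethyl)furan-2(5H)-one (both C5 epimers), via diol ester 12 (not isolated)
Conditions: HF·pyridine, THF, 0 °C → rt; then p-TsOH·H2O (10 mol%), toluene, 40 °C
Reagents that add atoms: none
Why: fluoride-driven desilylation frees the C5 hydroxyl, which sits cis to the ester on the tetrasubstituted alkene and closes the five-membered lactone by acid-catalysed intramolecular transesterification, while the C1' hydroxyl cannot compete because it would form a four-membered ring and C1' itself is not touched.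

**Step 5**
Reactants: 13 4-bromo-3-[(1R)-1-hydroxybutyl]-5-(tribromomethyl)furan-2(5H)-one
Product: 14 4-bromo-5-(dibromomethylene)-3-[(1R)-1-hydroxybutyl]furan-2(5H)-one (target)
Conditions: i-Pr2NEt (1.5 equiv), CH2Cl2, −20 → 0 °C
Reagents that add atoms: none
Why: E1cB dehydrobromination in which a hindered tertiary amine removes the vinylogously acidic C5–H (the anion is an aromatic 2-oxidofuran) and bromide leaves from the adjacent CBr3 group, giving the C5=C6Br2 alkene with no E/Z question because both C6 substituents are bromine, so both C5 epimers converge and (R)-C1' is untouched.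

**Compound list**

1 | methyl propiolate | C#CC(=O)OC | starting material
2 | bromal (tribromoacetaldehyde) | O=CC(Br)(Br)Br | starting material
3 | lithium methyl propiolate (methyl 3-lithioprop-2-ynoate) | [Li]C#CC(=O)OC | intermediate
4 | lithium alkoxide of 5 (lithium 1,1,1-tribromo-5-methoxy-5-oxopent-3-yn-2-olate) | [Li]OC(C#CC(=O)OC)C(Br)(Br)Br | intermediate
5 | methyl 5,5,5-tribromo-4-hydroxypent-2-ynoate (racemic) | COC(=O)C#CC(O)C(Br)(Br)Br | intermediate
6 | methyl 5,5,5-tribromo-4-[(tert-butyldimethylsilyl)oxy]pent-2-ynoate (racemic) | COC(=O)C#CC(O[Si](C)(C)C(C)(C)C)C(Br)(Br)Br | intermediate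
7 | butanal | CCCC=O | starting material
8 | bromotrimethylsilane | C[Si](C)(C)Br | starting material
9 | silyl bromoallenolate: 3,5,5,5-tetrabromo-4-[(tert-butyldimethylsilyl)oxy]-1-methoxy-1-[(trimethylsilyl)oxy]penta-1,2-diene (isomer mixture) | COC(O[Si](C)(C)C)=C=C(Br)C(O[Si](C)(C)C(C)(C)C)C(Br)(Br)Br | intermediate
10 | O-trimethylsilyl ether of 11: methyl (2E)-3,5,5,5-tetrabromo-4-[(tert-butyldimethylsilyl)oxy]-2-[(1R)-1-[(trimethylsilyl)oxy]butyl]pent-2-enoate | CCC[C@@H](O[Si](C)(C)C)/C(C(=O)OC)=C(\Br)C(O[Si](C)(C)C(C)(C)C)C(Br)(Br)Br | intermediate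
11 | methyl (2E)-3,5,5,5-tetrabromo-4-[(tert-butyldimethylsilyl)oxy]-2-[(1R)-1-hydroxybutyl]pent-2-enoate (Br cis to C1', ester cis to C5; C5 epimers) | CCC[C@@H](O)/C(C(=O)OC)=C(\Br)C(O[Si](C)(C)C(C)(C)C)C(Br)(Br)Br | intermediate
12 | methyl (2E)-3,5,5,5-tetrabromo-4-hydroxy-2-[(1R)-1-hydroxybutyl]pent-2-enoate (C5 epimers) | CCC[C@@H](O)/C(C(=O)OC)=C(\Br)C(O)C(Br)(Br)Br | intermediate
13 | 4-bromo-3-[(1R)-1-hydroxybutyl]-5-(tribromomethyl)furan-2(5H)-one (C5 epimers) | CCC[C@@H](O)C1=C(Br)C(C(Br)(Br)Br)OC1=O | intermediate
14 | 4-bromo-5-(dibromomethylene)-3-[(1R)-1-hydroxybutyl]furan-2(5H)-one | CCC[C@@H](O)C1=C(Br)C(=C(Br)Br)OC1=O | target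

**Step count**

Total: 5 steps. Longest linear sequence: 5 steps (1 → 5 → 6 → 11 → 13 → 14).

**Steps most likely to fail**

1. Step 3 (proposed new method). Bromide may add too slowly to the hindered internal ynoate, since bromotrimethylsilane is a weaker halide donor than the iodide. The allenolate may be protonated to a simple β-bromoacrylate before the aldol. The aldehyde may approach from the wrong side and give the alkene isomer that cannot lactonise. Face selection on butanal may be poor, or uneven between the two C5 epimers.
   Fallback, known chemistry only, setting out from butanal 7 and coming back at target 14. Triethyl phosphonoacetate is alkylated with chloroacetone (NaH, THF) to ethyl 2-(diethoxyphosphoryl)-4-oxopentanoate F1. Horner–Wadsworth–Emmons olefination of 7 (K2CO3, H2O/THF) should give ethyl 2-butylidene-4-oxopentanoate F2. Hydrogenation (H2, Pd/C, EtOAc) gives ethyl 2-butyl-4-oxopentanoate F3, and saponification (NaOH, aqueous EtOH; then HCl) gives 2-butyl-4-oxopentanoic acid F4. Bromination (Br2, CHCl3) leads to 3,5,5-tribromo-2-butyl-4-oxopentanoic acid F5. Hot concentrated H2SO4 then effects cyclisation, dehydration and dehydrogenation, a known reaction of brominated 2-alkyl-4-oxopentanoic acids, and should give 4-bromo-3-butyl-5-(dibromomethylene)furan-2(5H)-one F6, to be separated from its monobromomethylene congener. Wohl–Ziegler bromination at the allylic C1' (NBS, dibenzoyl peroxide, PhCF3, reflux) gives racemic 4-bromo-3-(1-bromobutyl)-5-(dibromomethylene)furan-2(5H)-one F7. Solvolysis in warm aqueous DMSO gives racemic 4-bromo-5-(dibromomethylene)-3-(1-hydroxybutyl)furan-2(5H)-one F8. Dess–Martin oxidation gives 4-bromo-3-butanoyl-5-(dibromomethylene)furan-2(5H)-one F9. Corey–Bakshi–Shibata reduction ((S)-2-methyl-CBS-oxazaborolidine, catecholborane, toluene, −78 °C), with the bromoalkenyl group as the large substituent, should deliver the (R)-alcohol 14.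

2. Step 1. The tribromomethyl alkoxide may fragment in a haloform-type cleavage. The acetylide may attack a bromine of the CBr3 group instead of the carbonyl. Lithium methyl propiolate may decompose or self-condense if the temperature rises.
   Fallback, setting out from methyl propiolate 1 and coming back at alcohol 5. Compound 1 is converted (AgNO3, aqueous NH3, MeOH) into silver methyl propiolate F10. With Cp2ZrCl2 (stoichiometric) and AgOTf (catalytic) in CH2Cl2 at room temperature this should give the alkynylzirconocene chloride F11. F11 adds to bromal 2 under neutral, Lewis-acidic conditions to give the zirconocene chloride alkoxide F12, and aqueous work-up gives 5. This is a known non-basic route to γ-hydroxy ynoates from base-sensitive aldehydes.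

3. Step 4. The tert-butyldimethylsilyl ether, flanked by the tribromomethyl group, may resist cleavage. Forcing fluoride conditions may instead degrade the tribromomethyl carbinol (gem-dibromoepoxide formation, premature elimination) before the ring closes.
   Fallback, a change of protecting-group strategy, setting out from alcohol 5 and coming back at lactone 13. Compound 5 is silylated (TESOTf, 2,6-lutidine, CH2Cl2, −78 °C) to the triethylsilyl ynoate F13. The conditions of step 3 with 7 and 8 should carry it through the triethylsilyl bromoallenolate F14 and the O-trimethylsilyl ether F15 to the triethylsilyl analogue of 11, F16. The less hindered silyl ether is then removed with AcOH/THF/H2O at room temperature, and p-TsOH·H2O in toluene at 40 °C closes the lactone through 12 to 13, with no fluoride used.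

**Further compounds**

F1 | step 3 | ethyl 2-(diethoxyphosphoryl)-4-oxopentanoate | CCOC(=O)C(CC(C)=O)P(=O)(OCC)OCC
F2 | step 3 | ethyl 2-butylidene-4-oxopentanoate | CCCC=C(CC(C)=O)C(=O)OCC
F3 | step 3 | ethyl 2-butyl-4-oxopentanoate | CCCCC(CC(C)=O)C(=O)OCC
F4 | step 3 | 2-butyl-4-oxopentanoic acid | CCCCC(CC(C)=O)C(=O)O
F5 | step 3 | 3,5,5-tribromo-2-butyl-4-oxopentanoic acid | CCCCC(C(Br)C(=O)C(Br)Br)C(=O)O
F6 | step 3 | 4-bromo-3-butyl-5-(dibromomethylene)furan-2(5H)-one | CCCCC1=C(Br)C(=C(Br)Br)OC1=O
F7 | step 3 | 4-bromo-3-(1-bromobutyl)-5-(dibromomethylene)furan-2(5H)-one (racemic) | CCCC(Br)C1=C(Br)C(=C(Br)Br)OC1=O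
F8 | step 3 | 4-bromo-5-(dibromomethylene)-3-(1-hydroxybutyl)furan-2(5H)-one (racemic) | CCCC(O)C1=C(Br)C(=C(Br)Br)OC1=O
F9 | step 3 | 4-bromo-3-butanoyl-5-(dibromomethylene)furan-2(5H)-one | CCCC(=O)C1=C(Br)C(=C(Br)Br)OC1=O
F10 | step 1 | silver methyl propiolate (methyl 3-argentioprop-2-ynoate) | COC(=O)C#C[Ag]
F11 | step 1 | chloro(3-methoxy-3-oxoprop-1-yn-1-yl)zirconocene | COC(=O)C#C[Zr](Cl)(C1C=CC=C1)C1C=CC=C1
F12 | step 1 | zirconocene chloride alkoxide of 5 | COC(=O)C#CC(O[Zr](Cl)(C1C=CC=C1)C1C=CC=C1)C(Br)(Br)Br
F13 | step 4 | methyl 5,5,5-tribromo-4-[(triethylsilyl)oxy]pent-2-ynoate (racemic) | COC(=O)C#CC(O[Si](CC)(CC)CC)C(Br)(Br)Br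
F14 | step 4 | 3,5,5,5-tetrabromo-1-methoxy-4-[(triethylsilyl)oxy]-1-[(trimethylsilyl)oxy]penta-1,2-diene | COC(O[Si](C)(C)C)=C=C(Br)C(O[Si](CC)(CC)CC)C(Br)(Br)Br
F15 | step 4 | methyl (2E)-3,5,5,5-tetrabromo-4-[(triethylsilyl)oxy]-2-[(1R)-1-[(trimethylsilyl)oxy]butyl]pent-2-enoate | CCC[C@@H](O[Si](C)(C)C)/C(C(=O)OC)=C(\Br)C(O[Si](CC)(CC)CC)C(Br)(Br)Br
F16 | step 4 | methyl (2E)-3,5,5,5-tetrabromo-2-[(1R)-1-hydroxybutyl]-4-[(triethylsilyl)oxy]pent-2-enoate | CCC[C@@H](O)/C(C(=O)OC)=C(\Br)C(O[Si](CC)(CC)CC)C(Br)(Br)Br
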